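0.200 M of nucleophile over electrophile: this excess, the same in the flask and in birch, makes electrophile the limiting reagent if the two are used one for one, and it gives me a curve to draw.

| flask | electrophile | nucleophile | free base | remark | time |
|---|---|---|---|---|---|
| birch | 1 M | 1.2 M | 1 M | run made earlier |  |
| ash | 1 M | 1.2 M | 1.5 M | run made earlier |  |
| cedar | 0.50 M | 1.2 M | 2 M | run made earlier |  |
| flask | 1.0 M | 1.20 M | 2.00 M |  | 4.0 d |

| run | time / d | electrophile / % | target / % |
|---|---|---|---|
| birch | 0.333 | 56.0 | 45.2 |
| birch | 0.625 | 40.9 | 58.8 |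
| birch | 1.04 | 29.3 | 70.7 |
| birch | 1.25 | 26.2 | 74.3 |
| birch | 1.67 | 20.1 | 80.0 |
| birch | 2.08 | 15.3 | 82.5 |
| birch | 2.50 | 12.9 | 86.1 |
| ash | 0.125 | 77.0 | 21.9 |
| ash | 0.333 | 56.9 | 44.9 |
| ash | 0.625 | 40.6 | 59.6 |
| ash | 1.04 | 29.3 | 70.9 |
| ash | 1.67 | 20.3 | 79.6 |
| ash | 2.08 | 16.2 | 83.8 |
| ash | 2.50 | 12.5 | 86.5 |
| cedar | 0.500 | 39.9 | 60.0 |
| cedar | 1.04 | 19.7 | 80.2 |
| cedar | 1.25 | 15.5 | 84.4 |
| cedar | 2.08 | 6.3 | 93.3 |
| cedar | 2.50 | 4.1 | 95.8 |

(readings scatter by 0.5 percentage points)

- part of the electrophile that has reacted at 4.0 d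
- share of free nucleophile in free nucleophile and protonated nucleophile together, at 4.0 d

- the earlier runs do not show how much of nucleophile is bound; that part of a forecast is a guess

On that count, c nucleophile equals c electrophile plus the excess, and for a second-order step ln(c nucleophile / c electrophile) climbs straight with time, with slope k times the excess. Birch starts this curve at 0.182. Its first reading, at 0.333 d, gives a steep start, k = 1.85 M⁻¹ d⁻¹. Then the curve bends: from 1.25 d to 2.50 d it goes from 0.567 to 0.936, which reads as 1.48 M⁻¹ d⁻¹, the late second-order constant. Cedar, with its excess of 0.700 M, reads 1.43 M⁻¹ d⁻¹ over the same stretch. Birch with 1 M of free base and ash with 1.5 M stand at 12.9% and 12.5% electrophile at 2.50 d, within the scatter of 0.5 percentage points, so I read the flask as birch continued. The straight stretch reaches 1.38 at 4.0 d, so c electrophile is 0.0673 M, and my conversion is 93.3%, with no level reached yet.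

The forecast says 93.2% and 97%, and of the second number it says: “This is an inference, not a measurement”.

The flask gives 92.8% and 98.8%.

    electrophile + nucleophile → acid set free + target (k = 0.00140 M⁻¹ min⁻¹)
    nucleophile + acid set free ⇌ protonated nucleophile, settled at all times (K = 16.0 M⁻¹)
    acid set free + free base ⇌ salt of the base, settled at all times (K = 1100 M⁻¹)
    acid set free + target → side product (k = 3.60 × 10⁻⁴ M⁻¹ min⁻¹)
    nucleophile → decomposition product (k = 2.70 × 10⁻⁷ min⁻¹)
    nucleophile ⇌ dormant form (K = 0.390, k = 3.50 × 10⁻⁴ min⁻¹)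

At 4.00 d the flask holds 0.924 M of salt of the base against 0.00234 M of protonated nucleophile, and the joining that forms the latter makes no difference to the conversion. My k reckoned 6.70% of the electrophile as remaining in the flask, which holds 7.20%. In a neighbour charged with 0.60 M of electrophile, the same k carries the logarithm to 4.24 and reckons 1.47% as remaining; that neighbour holds 1.4% of its electrophile.

The runs were computed on assumed constants; the scatter is artificial.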